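**Plan**
- Cuts: the acetates go back to silyl ethers, C11 is re-oxidised to a ketone, and C7=C8 is moved into conjugation as C8=C9. H5 is then removed as a C5=C6 alkene, and C7–C8 and C9–C10 are cut together in one retro-[4+2].
- Enabling feature (labdane numbering): ring A (C1–C5, C10) carries the C2 oxygen, the C4 gem-dimethyl pair, C20 on C10 and the C6–C7 arm, so it is a 4-oxygenated 1-vinyl-2,6,6-trimethylcyclohexene with the diene C10=C5–C6=C7. C17–C8–C9, with C11 as a carbonyl and the chain C12–C16 attached, is a methyl-capped ynone.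
- Forward order: ring A comes with ketoisophorone. The chain is made from (R)-3-methylglutaric acid monomethyl ester and a propynyl Grignard reagent. Ring B closes in one intermolecular Diels–Alder reaction that unites all twenty skeletal carbons.
- Stereochemistry: C2 comes from asymmetric transfer hydrogenation and C13 from the chiral monoester. C10 is relayed from C2 in the cycloaddition, C5 is set by hydrogenation anti to C20, and C9 by dienolate protonation anti to C20.
- Finish: C11 ketone to alcohol, radical deoxygenation, desilylation, double acetylation.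

Key step: step 10

Reading of the target: the SMILES corresponds to (2R,5R,9R,10R,13S). It is a trans-decalin with H5, H9 and the equatorial C2 acetate on one face, C20 and H2 on the other, and a trisubstituted C7=C8 alkene.

Assumption: the sense of induction in step 1 is taken from the aryl/alkenyl ketone model of the catalyst. If the S alcohol formed instead, the (S,S)-ligand would be used and nothing else would change.

**Step 1**
Reactants: 1 ketoisophorone (2,6,6-trimethylcyclohex-2-ene-1,4-dione)
Product: 2 (R)-4-hydroxy-2,6,6-trimethylcyclohex-2-en-1-one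
Conditions: RuCl[(R,R)-TsDPEN](p-cymene) (0.5 mol %), KOH (1 mol %), iPrOH, 25 °C
Reagents that add atoms: none
Why: Noyori-type asymmetric transfer hydrogenation reduces only the open C4 carbonyl, since the C1 carbonyl is walled in by the gem-dimethyl carbon and the methyl-bearing alkene carbon, and with the alkene carbon taking the place that an aryl group holds in the catalyst model the (R,R)-ligand should set the R carbinol centre, the future C2.

**Step 2**
Reactants: 2 (R)-4-hydroxy-2,6,6-trimethylcyclohex-2-en-1-one
Product: 3 (R)-4-(tert-butyldimethylsilyloxy)-2,6,6-trimethylcyclohex-2-en-1-one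
Conditions: TBSCl, imidazole, DMF, rt
Reagents that add atoms: tert-butyldimethylsilyl chloride, CC(C)(C)[Si](C)(C)Cl
Why: Standard imidazole-promoted silylation of a secondary allylic alcohol, done before the hydrogenation so that redox isomerisation of the allylic alcohol on palladium is excluded; the carbinol centre is not touched.

**Step 3**
Reactants: 3 (R)-4-(tert-butyldimethylsilyloxy)-2,6,6-trimethylcyclohex-2-en-1-one
Product: 4 (4S,6R)-4-(tert-butyldimethylsilyloxy)-2,2,6-trimethylcyclohexan-1-one (silyloxy group and C6 methyl cis)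
Conditions: H2 (1 bar), 10% Pd/C, EtOAc, rt
Reagents that add atoms: none
Why: Heterogeneous hydrogenation of a conjugated trisubstituted alkene, in which hydrogen should arrive anti to the neighbouring silyloxy group and give the cis isomer, although the C6 centre is erased in step 4 and its epimer would serve equally.

**Step 4**
Reactants: 4 (4S,6R)-4-(tert-butyldimethylsilyloxy)-2,2,6-trimethylcyclohexan-1-one
Product: 6 (S)-4-(tert-butyldimethylsilyloxy)-2,6,6-trimethylcyclohex-1-en-1-yl trifluoromethanesulfonate, via lithium enolate 5 (not isolated)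
Conditions: LiN(iPr)2, THF, −78 to 0 °C; PhNTf2, −78 °C to rt
Reagents that add atoms: N-phenylbis(trifluoromethanesulfonimide), O=S(=O)(N(c1ccccc1)S(=O)(=O)C(F)(F)F)C(F)(F)F
Why: Enol triflate formation: C2 of the ketone is quaternary, so deprotonation can only occur at C6 and gives one tetrasubstituted enolate, which PhNTf2 sulfonylates on oxygen as known for 2,2,6-trimethylcyclohexanones.

**Step 5**
Reactants: 6 (S)-4-(tert-butyldimethylsilyloxy)-2,6,6-trimethylcyclohex-1-en-1-yl trifluoromethanesulfonate; 7 tributyl(vinyl)stannane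
Product: 8 (S)-tert-butyldimethyl[(3,5,5-trimethyl-4-vinylcyclohex-3-en-1-yl)oxy]silane (the diene C10=C5–C6=C7)
Conditions: Pd2(dba)3 (2.5 mol %), AsPh3 (20 mol %), LiCl (3 equiv), NMP, 60 °C
Reagents that add atoms: tributyl(vinyl)stannane 7, C=C[Sn](CCCC)(CCCC)CCCC
Why: Stille coupling of an alkenyl triflate, with LiCl to assist oxidative addition to zerovalent palladium and the weakly bound AsPh3 to speed transmetalation from tin, a pairing that copes with the two flanking substituents of 2,6,6-trimethylcyclohexenyl triflates.

**Step 6**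
Reactants: 9 (R)-5-methoxy-3-methyl-5-oxopentanoic acid (methyl hydrogen (R)-3-methylglutarate)
Product: 10 methyl (R)-5-hydroxy-3-methylpentanoate
Conditions: BH3·SMe2 (1.1 equiv), THF, −10 °C to rt; H2O
Reagents that add atoms: none
Why: Borane reduces a free carboxylic acid much faster than an ester, so the acid terminus becomes the future C15 carbinol, the ester terminus stays as the future C11, and the methyl-bearing centre (future C13) is not involved.

**Step 7**
Reactants: 10 methyl (R)-5-hydroxy-3-methylpentanoate
Product: 11 methyl (R)-5-(tert-butyldimethylsilyloxy)-3-methylpentanoate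
Conditions: TBSCl, imidazole, CH2Cl2, 0 °C to rt
Reagents that add atoms: tert-butyldimethylsilyl chloride, CC(C)(C)[Si](C)(C)Cl
Why: Routine silylation of the primary alcohol, carried out on the crude hydroxy ester to forestall lactonisation.

**Step 8**
Reactants: 11 methyl (R)-5-(tert-butyldimethylsilyloxy)-3-methylpentanoate
Product: 12 (R)-5-(tert-butyldimethylsilyloxy)-N-methoxy-N,3-dimethylpentanamide
Conditions: MeNH(OMe)·HCl (1.5 equiv), iPrMgCl (3 equiv), THF, −20 to 0 °C
Reagents that add atoms: N,O-dimethylhydroxylamine hydrochloride, CNOC.Cl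
Why: Aminolysis of the ester by the magnesium amide of N,O-dimethylhydroxylamine, the usual direct ester-to-Weinreb-amide conversion, which is compatible with the silyl ether.

**Step 9**
Reactants: 12 (R)-5-(tert-butyldimethylsilyloxy)-N-methoxy-N,3-dimethylpentanamide; 13 1-propynylmagnesium bromide
Product: 15 (R)-8-(tert-butyldimethylsilyloxy)-6-methyloct-2-yn-4-one, via magnesium hemiaminal chelate 14 (not isolated)
Conditions: THF, 0 °C to rt; aq NH4Cl
Reagents that add atoms: 1-propynylmagnesium bromide 13, CC#C[Mg]Br
Why: Weinreb ketone synthesis: the chelated tetrahedral adduct holds until work-up, so only one propynyl group is taken up and the ynone is not exposed to the Grignard reagent.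

**Step 10**
Reactants: 8 (S)-tert-butyldimethyl[(3,5,5-trimethyl-4-vinylcyclohex-3-en-1-yl)oxy]silane; 15 (R)-8-(tert-butyldimethylsilyloxy)-6-methyloct-2-yn-4-one
Product: 16 (2R,10R,13R)-2,15-bis(tert-butyldimethylsilyloxy)labda-5,8-dien-11-one (ring B a 1,4-cyclohexadiene with C5=C6 and C8=C9; C20 on the face of H2)
Conditions: 8 (1.5 equiv), Me2AlCl (1.2 equiv), CH2Cl2, −40 °C to rt; aq potassium sodium tartrate
Reagents that add atoms: none
Why: Binding of Me2AlCl to the C11 carbonyl lowers the alkyne LUMO, and a concerted but strongly asynchronous [4+2] cycloaddition follows in which C7–C8 bonding runs ahead of C9–C10 bonding. The closest known reactions are the Diels–Alder additions of 1-vinyl-2,6,6-trimethylcyclohexene to acetylenic esters, which build the drimane decalin, and the Lewis-acid-promoted Diels–Alder reactions of alkynyl ketones. Ring B closes by intermolecular six-membered cycloaddition across C7 and C10 of the s-cis diene and emerges as a 1,4-cyclohexadiene whose two alkenes differ in substitution and conjugation. C10, the only new stereocentre, is governed by C2: with the silyloxy group equatorial the ring A half-chair turns its pseudoaxial C4 methyl to the face of the axial H2, the ynone adds to the other face and C20 is pushed to the side of H2, whereas the competing transition state would need the silyloxy group axial and 1,3-diaxial to both that methyl and the emerging C20. Regioselectivity is needed and rests on polarity, since unsubstituted C7 carries the largest HOMO coefficient of the diene and the methyl-bearing β-carbon C8 the largest LUMO coefficient of the complexed ynone, so acyl-bearing C9 ends on C10. Because the dienophile is an sp-hybridised rod it brings little bulk to the crowded C10 terminus and raises no endo/exo question, and Me2AlCl scavenges protons so that diene and silyl ethers should survive.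

**Step 11**
Reactants: 16 (2R,10R,13R)-2,15-bis(tert-butyldimethylsilyloxy)labda-5,8-dien-11-one
Product: 17 (2R,5R,10R,13R)-2,15-bis(tert-butyldimethylsilyloxy)labd-8-en-11-one (trans-decalin, H5 anti to C20)
Conditions: H2 (4 bar), 10% Pd/C, EtOAc, rt
Reagents that add atoms: none
Why: Heterogeneous hydrogenation distinguishes the two alkenes because the tetrasubstituted acyl-bearing C8=C9 bond cannot reach the metal surface, and the trisubstituted C5=C6 bond can lie on it only with the face opposite axial C20, so H5 is delivered anti to C20 and the trans-decalin results, as with the drimane-type adducts of the parent diene.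

**Step 12**
Reactants: 17 (2R,5R,10R,13R)-2,15-bis(tert-butyldimethylsilyloxy)labd-8-en-11-one
Product: 19 (2R,5R,9R,10R,13R)-2,15-bis(tert-butyldimethylsilyloxy)labd-7-en-11-one (H9 syn to H5, acyl chain equatorial), via potassium dienolate 18 (not isolated)
Conditions: KOtBu (5 equiv), tBuOH–THF, rt; cannulation into cold 10% aq AcOH–Et2O, 0 °C
Reagents that add atoms: none
Why: Deconjugative protonation of a thermodynamic dienolate: under reversible deprotonation the rapidly formed cross-conjugated C12 enolate should drain into the linearly conjugated, transoid C7=C8–C9=C11 dienolate (its exocyclic C8=C17 counterpart would be cisoid and would press C17 against the C11 substituents), and a fast inverse quench protonates C9, the carbon of highest charge density, from the face away from axial C20, which places H9 syn to H5 and the acyl chain equatorial.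

**Step 13**
Reactants: 19 (2R,5R,9R,10R,13R)-2,15-bis(tert-butyldimethylsilyloxy)labd-7-en-11-one
Product: 20 (2R,5R,9R,10R,13R)-2,15-bis(tert-butyldimethylsilyloxy)labd-7-en-11-ol (C11 configuration open)
Conditions: iBu2AlH, CH2Cl2, −78 °C; aq potassium sodium tartrate
Reagents that add atoms: none
Why: Carbonyl reduction by a Lewis acidic, non-basic aluminium hydride at low temperature avoids enolisation and thus reconjugation or C9 epimerisation; the new C11 carbinol centre is not controlled because it is removed in step 15.

**Step 14**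
Reactants: 20 (2R,5R,9R,10R,13R)-2,15-bis(tert-butyldimethylsilyloxy)labd-7-en-11-ol
Product: 23 O-[2,15-bis(tert-butyldimethylsilyloxy)labd-7-en-11-yl] S-methyl dithiocarbonate, via potassium alkoxide 21 (not isolated), via potassium xanthate 22 (not isolated)
Conditions: KN(SiMe3)2, THF, −78 to 0 °C; CS2; MeI, 0 °C to rt
Reagents that add atoms: carbon disulfide, S=C=S; iodomethane, CI
Why: Xanthate formation by the alkoxide, CS2 and MeI sequence, the most dependable thiocarbonylation for a hindered secondary alcohol, leaves all stereocentres and the alkene untouched.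

**Step 15**
Reactants: 23 O-[2,15-bis(tert-butyldimethylsilyloxy)labd-7-en-11-yl] S-methyl dithiocarbonate
Product: 24 (2R,5R,9R,10R,13S)-2,15-bis(tert-butyldimethylsilyloxy)labd-7-ene
Conditions: Bu3SnH (3 equiv, 0.3 M), AIBN (0.2 equiv), toluene, 85 °C
Reagents that add atoms: none
Why: Barton–McCombie deoxygenation: stannyl radical addition to the thiocarbonyl group and fragmentation give the secondary C11 radical, which a high stannane concentration should quench faster than it can close onto C8 of the homoallylic alkene, so C11 becomes a methylene group and C9 stays as set.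

**Step 16**
Reactants: 24 (2R,5R,9R,10R,13S)-2,15-bis(tert-butyldimethylsilyloxy)labd-7-ene
Product: 25 (2R,5R,9R,10R,13S)-labd-7-ene-2,15-diol
Conditions: Bu4NF (4 equiv), THF, rt to 45 °C
Reagents that add atoms: none
Why: Fluoride-induced cleavage of both silyl ethers under essentially neutral conditions, which spare the acid-sensitive trisubstituted alkene.

**Step 17**
Reactants: 25 (2R,5R,9R,10R,13S)-labd-7-ene-2,15-diol
Product: 26 (2R,5R,9R,10R,13S)-labd-7-ene-2,15-diyl diacetate (CNP0220683.1)
Conditions: Ac2O, pyridine, DMAP (cat), CH2Cl2, rt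
Reagents that add atoms: acetic anhydride, CC(=O)OC(C)=O
Why: DMAP-catalysed acylation esterifies the primary C15 and the equatorial secondary C2 hydroxyl groups with retention, giving the target.

**Compound list**
1 | ketoisophorone (2,6,6-trimethylcyclohex-2-ene-1,4-dione) | CC1=CC(=O)CC(C)(C)C1=O | starting material
2 | (R)-4-hydroxy-2,6,6-trimethylcyclohex-2-en-1-one | CC1=C[C@H](O)CC(C)(C)C1=O | intermediate
3 | (R)-4-(tert-butyldimethylsilyloxy)-2,6,6-trimethylcyclohex-2-en-1-one | CC1=C[C@H](O[Si](C)(C)C(C)(C)C)CC(C)(C)C1=O | intermediate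
4 | (4S,6R)-4-(tert-butyldimethylsilyloxy)-2,2,6-trimethylcyclohexan-1-one | C[C@@H]1C[C@H](O[Si](C)(C)C(C)(C)C)CC(C)(C)C1=O | intermediate
5 | lithium (S)-4-(tert-butyldimethylsilyloxy)-2,6,6-trimethylcyclohex-1-en-1-olate | [Li+].[O-]C1=C(C)C[C@H](O[Si](C)(C)C(C)(C)C)CC1(C)C | intermediate
6 | (S)-4-(tert-butyldimethylsilyloxy)-2,6,6-trimethylcyclohex-1-en-1-yl trifluoromethanesulfonate | O=S(=O)(OC1=C(C)C[C@H](O[Si](C)(C)C(C)(C)C)CC1(C)C)C(F)(F)F | intermediate
7 | tributyl(vinyl)stannane | C=C[Sn](CCCC)(CCCC)CCCC | starting material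
8 | (S)-tert-butyldimethyl[(3,5,5-trimethyl-4-vinylcyclohex-3-en-1-yl)oxy]silane | C=CC1=C(C)C[C@H](O[Si](C)(C)C(C)(C)C)CC1(C)C | intermediate
9 | (R)-5-methoxy-3-methyl-5-oxopentanoic acid | OC(=O)C[C@@H](C)CC(=O)OC | starting material
10 | methyl (R)-5-hydroxy-3-methylpentanoate | OCC[C@@H](C)CC(=O)OC | intermediate
11 | methyl (R)-5-(tert-butyldimethylsilyloxy)-3-methylpentanoate | CC(C)(C)[Si](C)(C)OCC[C@@H](C)CC(=O)OC | intermediate
12 | (R)-5-(tert-butyldimethylsilyloxy)-N-methoxy-N,3-dimethylpentanamide | CC(C)(C)[Si](C)(C)OCC[C@@H](C)CC(=O)N(C)OC | intermediate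
13 | 1-propynylmagnesium bromide | CC#C[Mg]Br | starting material
14 | bromomagnesium hemiaminal chelate from 12 and 13 (hemiaminal carbon undefined, lost on work-up) | CC(C)(C)[Si](C)(C)OCC[C@@H](C)CC(O[Mg]Br)(C#CC)N(C)OC | intermediate
15 | (R)-8-(tert-butyldimethylsilyloxy)-6-methyloct-2-yn-4-one | CC(C)(C)[Si](C)(C)OCC[C@@H](C)CC(=O)C#CC | intermediate
16 | (2R,10R,13R)-2,15-bis(tert-butyldimethylsilyloxy)labda-5,8-dien-11-one | CC(C)(C)[Si](C)(C)OCC[C@@H](C)CC(=O)C1=C(C)CC=C2C(C)(C)C[C@@H](O[Si](C)(C)C(C)(C)C)C[C@@]12C | intermediate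
17 | (2R,5R,10R,13R)-2,15-bis(tert-butyldimethylsilyloxy)labd-8-en-11-one | CC(C)(C)[Si](C)(C)OCC[C@@H](C)CC(=O)C1=C(C)CC[C@@H]2C(C)(C)C[C@@H](O[Si](C)(C)C(C)(C)C)C[C@@]12C | intermediate
18 | potassium 2,15-bis(tert-butyldimethylsilyloxy)labda-7,9(11)-dien-11-olate (enolate geometry open) | [K+].CC(C)(C)[Si](C)(C)OCC[C@@H](C)CC([O-])=C1C(C)=CC[C@@H]2C(C)(C)C[C@@H](O[Si](C)(C)C(C)(C)C)C[C@@]12C | intermediate
19 | (2R,5R,9R,10R,13R)-2,15-bis(tert-butyldimethylsilyloxy)labd-7-en-11-one | CC(C)(C)[Si](C)(C)OCC[C@@H](C)CC(=O)[C@@H]1C(C)=CC[C@@H]2C(C)(C)C[C@@H](O[Si](C)(C)C(C)(C)C)C[C@@]12C | intermediate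
20 | (2R,5R,9R,10R,13R)-2,15-bis(tert-butyldimethylsilyloxy)labd-7-en-11-ol (C11 open) | CC(C)(C)[Si](C)(C)OCC[C@@H](C)CC(O)[C@@H]1C(C)=CC[C@@H]2C(C)(C)C[C@@H](O[Si](C)(C)C(C)(C)C)C[C@@]12C | intermediate
21 | potassium alkoxide of 20 | [K+].CC(C)(C)[Si](C)(C)OCC[C@@H](C)CC([O-])[C@@H]1C(C)=CC[C@@H]2C(C)(C)C[C@@H](O[Si](C)(C)C(C)(C)C)C[C@@]12C | intermediate
22 | potassium O-(labd-7-en-11-yl) dithiocarbonate derived from 21 | [K+].CC(C)(C)[Si](C)(C)OCC[C@@H](C)CC(OC(=S)[S-])[C@@H]1C(C)=CC[C@@H]2C(C)(C)C[C@@H](O[Si](C)(C)C(C)(C)C)C[C@@]12C | intermediate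
23 | O-[2,15-bis(tert-butyldimethylsilyloxy)labd-7-en-11-yl] S-methyl dithiocarbonate | CC(C)(C)[Si](C)(C)OCC[C@@H](C)CC(OC(=S)SC)[C@@H]1C(C)=CC[C@@H]2C(C)(C)C[C@@H](O[Si](C)(C)C(C)(C)C)C[C@@]12C | intermediate
24 | (2R,5R,9R,10R,13S)-2,15-bis(tert-butyldimethylsilyloxy)labd-7-ene | CC(C)(C)[Si](C)(C)OCC[C@@H](C)CC[C@@H]1C(C)=CC[C@@H]2C(C)(C)C[C@@H](O[Si](C)(C)C(C)(C)C)C[C@@]12C | intermediate
25 | (2R,5R,9R,10R,13S)-labd-7-ene-2,15-diol | OCC[C@@H](C)CC[C@@H]1C(C)=CC[C@@H]2C(C)(C)C[C@@H](O)C[C@@]12C | intermediate
26 | (2R,5R,9R,10R,13S)-labd-7-ene-2,15-diyl diacetate | CC(=O)OCC[C@@H](C)CC[C@@H]1C(C)=CC[C@@H]2C(C)(C)C[C@@H](OC(C)=O)C[C@@]12C | target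

**Total step count:** 17
**Longest linear sequence:** 13 steps (steps 1–5 and 10–17)

**Steps most likely to fail**

**Step 10.**
- Risk: the β-methylated alkyne may add too slowly at the tetrasubstituted C10 terminus. Lewis-acid-induced isomerisation or oligomerisation of the diene could then take over. Regio- and facial selectivity may also erode if warming is needed.
- Fallback: it sets out from 12 and 8 and comes back at 16, and it installs C17 only after the cycloaddition. Weinreb amide 12 and ethynylmagnesium bromide give, through the magnesium hemiaminal chelate F1, the terminal ynone F2. This dienophile is much smaller and more electrophilic, so it should add to 8 at lower temperature under the same Lewis acid to give the 17-nor adduct F3. Conjugate addition of Me2CuLi in the presence of Me3SiCl to the now unsubstituted C8 gives the trimethylsilyl enol ether F4. Saegusa–Ito oxidation with Pd(OAc)2 can eliminate only toward C8, because C10 bears no hydrogen, so it restores C8=C9 and delivers 16.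

**Step 12.**
- Risk: the C12 enolate may remain the dominant species, deprotonation may stray to C17, or the alkene may slip back into conjugation during the quench.
- Fallback: it sets out from 17 and comes back at 19, and it generates the same dienolate by reduction instead of deprotonation, so the acidity of C12 plays no part. Wohl–Ziegler bromination (NBS, AIBN, solid K2CO3, PhCF3, reflux) should attack the ring allylic methylene C7 rather than the C17 methyl, as it does in the β-ionone and β-cyclogeranate series, to give the 7-bromo enone F5. Zinc dust in Et2O–AcOH at 0 °C converts it into the bromozinc dienolate F6, whose unsaturation is fixed by the site of the bromine. Protonation at C9 anti to C20 then gives 19.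

**Step 15.**
- Risk: the C11 radical may close onto C8 and reopen with a 1,2-vinyl shift that enlarges ring B. The crowded xanthate may also undergo thermal syn-elimination or react sluggishly.
- Fallback: it sets out from 20 and comes back at 24, bypassing steps 14 and 15 by an electron-transfer deoxygenation. BuLi converts 20 into the lithium alkoxide F7, and ClP(O)(NMe2)2 turns this into the tetramethylphosphorodiamidate F8. Lithium in EtNH2–THF–tBuOH at 0 °C cleaves the C11–O bond of F8. Any radical formed is reduced to the carbanion and protonated faster than it can reach the alkene, while the trisubstituted alkene and the silyl ethers are left alone.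

**Further compounds**
F1 | step 10 | bromomagnesium hemiaminal chelate from 12 and ethynylmagnesium bromide | CC(C)(C)[Si](C)(C)OCC[C@@H](C)CC(O[Mg]Br)(C#C)N(C)OC
F2 | step 10 | (R)-7-(tert-butyldimethylsilyloxy)-5-methylhept-1-yn-3-one | CC(C)(C)[Si](C)(C)OCC[C@@H](C)CC(=O)C#C
F3 | step 10 | (2R,10R,13R)-2,15-bis(tert-butyldimethylsilyloxy)-17-norlabda-5,8-dien-11-one | CC(C)(C)[Si](C)(C)OCC[C@@H](C)CC(=O)C1=CCC=C2C(C)(C)C[C@@H](O[Si](C)(C)C(C)(C)C)C[C@@]12C
F4 | step 10 | 2,15-bis(tert-butyldimethylsilyloxy)-11-trimethylsilyloxylabda-5,9(11)-diene (C8 and enol ether geometry open) | CC(C)(C)[Si](C)(C)OCC[C@@H](C)CC(O[Si](C)(C)C)=C1C(C)CC=C2C(C)(C)C[C@@H](O[Si](C)(C)C(C)(C)C)C[C@@]12C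
F5 | step 12 | 7-bromo-2,15-bis(tert-butyldimethylsilyloxy)labd-8-en-11-one (C7 open) | CC(C)(C)[Si](C)(C)OCC[C@@H](C)CC(=O)C1=C(C)C(Br)C[C@@H]2C(C)(C)C[C@@H](O[Si](C)(C)C(C)(C)C)C[C@@]12C
F6 | step 12 | bromozinc 2,15-bis(tert-butyldimethylsilyloxy)labda-7,9(11)-dien-11-olate | CC(C)(C)[Si](C)(C)OCC[C@@H](C)CC(O[Zn]Br)=C1C(C)=CC[C@@H]2C(C)(C)C[C@@H](O[Si](C)(C)C(C)(C)C)C[C@@]12C
F7 | step 15 | lithium alkoxide of 20 | [Li+].CC(C)(C)[Si](C)(C)OCC[C@@H](C)CC([O-])[C@@H]1C(C)=CC[C@@H]2C(C)(C)C[C@@H](O[Si](C)(C)C(C)(C)C)C[C@@]12C
F8 | step 15 | 2,15-bis(tert-butyldimethylsilyloxy)labd-7-en-11-yl N,N,N',N'-tetramethylphosphorodiamidate | CC(C)(C)[Si](C)(C)OCC[C@@H](C)CC(OP(=O)(N(C)C)N(C)C)[C@@H]1C(C)=CC[C@@H]2C(C)(C)C[C@@H](O[Si](C)(C)C(C)(C)C)C[C@@]12C
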